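(All runs are simulated for substances that don't exist; the scatter is artificial.)

How much complex with one exchanged stands beside a given amount of starting complex hangs on one number, r: the rate constant of the second exchange divided by that of the first, usually called the selectivity factor.

| setting | dusk | amber | green | teal |
|---|---|---|---|---|
| starting complex | 1 M | 1.0 M | 1.0 M | 1.0 M |
| incoming ligand | 0.59 M (in portions, 4) | 0.500 M (in portions, 4) | 1.20 M (in portions, 4) | 3.00 M (in portions, 4) |
| remark | run made earlier; portions every 3.0 h | the portions of incoming ligand follow each other after 3.0 h, the first at the start | the portions of incoming ligand follow each other after 3.0 h, the first at the start | the portions of incoming ligand follow each other after 3.0 h, the first at the start |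
| time |  | 2.5 d | 2.5 d | 2.5 d |

dusk run (percent of the starting complex charged)

| time / h | complex with one exchanged / % |
|---|---|
| 4.00 | 12.3 |
| 10.0 | 31.8 |
| 20.0 | 43.8 |
| 30.0 | 44.4 |
| 40.0 | 45.3 |

(standard deviation of a reading: 0.5 percentage points)

- steps that have been proposed: starting complex + incoming ligand -> leaving ligand + complex with one exchanged; complex with one exchanged + incoming ligand -> leaving ligand + complex with two exchanged; complex with two exchanged + incoming ligand -> leaving ligand + complex with three exchanged; complex with three exchanged + incoming ligand -> leaving ligand + complex with four exchanged; incoming ligand <-> dormant form; starting complex -> decomposition product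
- no earlier run changes the charge of incoming ligand; that part of a forecast is a guess

- final complex with one exchanged, as a percentage of the starting complex charged, for each flask in turn (amber, green, teal)

1. Let x and y be [starting complex] and [complex with one exchanged] as fractions of the charge, and neglect decomposition. Both exchanges run in proportion to [incoming ligand], so dividing one rate by the other removes that concentration, and with it time, the portions and the dormant form. Integrating gives y = (x^r − x)/(1 − r).

2. In dusk, y reads 44.4% after 30.0 h and 45.3% after 40.0 h. I take the last reading as the end and assume the 0.59 M of ligand sits in the first two products. That leaves 6.85% with two exchanged and x = 47.9%. To first order, the two-exchanged fraction is r(−ln x − 1 + x), so the reading gives r = 0.318: how readily a once-exchanged complex takes ligand, compared with a fresh one.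

3. The curve peaks at y = r^(r/(1 − r)) = 58.6%, at an uptake of 1.04 ligands per complex. Amber's charge gives me y = 39.7%. Green's 1.20 per complex is more than that uptake, so I say about 58.6%.

4. Was one number enough? Not for teal: r turns x into y, but turning teal's charge into x needs the third and fourth steps, which dusk does not show. If they ran at the second step's pace, x^r would be about exp(−2.00), so y would be about 19.8%, a guess.

5. The forecast gave 40%, 55% and 5%, saying “excess ligand drives mono on to higher exchange”, and for teal my figure is higher.

The flasks give 40.2%, 57.2% and 16.5%.

    starting complex + incoming ligand → leaving ligand + complex with one exchanged (k = 8.60 × 10⁻⁵ L mol⁻¹ s⁻¹)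
    complex with one exchanged + incoming ligand → leaving ligand + complex with two exchanged (k = 2.90 × 10⁻⁵ L mol⁻¹ s⁻¹)
    complex with two exchanged + incoming ligand → leaving ligand + complex with three exchanged (k = 4.20 × 10⁻⁵ L mol⁻¹ s⁻¹)
    complex with three exchanged + incoming ligand → leaving ligand + complex with four exchanged (k = 7.50 × 10⁻⁵ L mol⁻¹ s⁻¹)
    incoming ligand ⇌ dormant form (K = 0.110, k = 2.20 × 10⁻⁴ s⁻¹)
    starting complex → decomposition product (k = 4.80 × 10⁻⁸ s⁻¹)

Teal ends with 51.1% complex with four exchanged and 0.147% starting complex. Put into the curve with r = 0.318, that x gives y = 18.2%, where teal holds 16.5%.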